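**Retrosynthetic overview**

- The target is disconnected at C1'–C2' (sp3–sp2 Negishi coupling) into a ring epoxy iodide and the (E)-alkenyl iodide of the side chain; the alkenyl iodide comes from (2E,6E)-farnesol and 1-(trimethylsilyl)propyne by propargylation and carboalumination/iodination. The γ-hydroxy enone is revealed last by ketal hydrolysis and opening of a β,γ-epoxy ketone.
- The epoxy iodide comes from an epoxy alcohol, made by hydroxyl-directed, ligand-controlled epoxidation run as a kinetic resolution of a racemic homoallylic alcohol. That alcohol comes from 3-methoxy-5-methylbenzoic acid by Birch reduction, ketalisation/esterification and hydride reduction.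
- Feature: with the ring numbered C1 (C=O), C2, C3 (C–Me), C4 (CH–OH), C5 (CH–chain), C6 and the chain from C1', the six ring carbons, the C3 methyl, the C1 oxygen and C1' are the atoms of the benzoic acid. The C4 hydroxyl is cis to the C1' arm on C5, so a hydroxyl on C1' can hand the oxygen to C4.
- Rings: the carbocycle is the former arene ring and is never closed. The only ring formed is a temporary oxirane across C3–C4 (step 4), opened again in step 12.

Key step: step 4

Assumption: one enantiomer of the ligand epoxidises the (S)-alcohol faster; which one is to be established on the first run.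

**Ring fragment**

Step 1
Reactants: 1 3-methoxy-5-methylbenzoic acid
Product: 2 rac-3-methoxy-5-methylcyclohexa-2,5-diene-1-carboxylic acid
Conditions: Li, NH3(l)/THF, −78 °C; solid NH4Cl; cold dil. HCl to pH 3–4, EtOAc extraction, used crude
Reagents that add atoms: none
Why: Birch reduction of a benzoic acid protonates the carboxyl-bearing carbon and the carbon para to it, so methoxy and methyl stay on the two surviving double bonds and the future C5 becomes sp3 (racemic).

Step 2
Reactants: 2 rac-3-methoxy-5-methylcyclohexa-2,5-diene-1-carboxylic acid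
Product: 3 rac-methyl 5,5-dimethoxy-3-methylcyclohex-2-ene-1-carboxylate
Conditions: MeOH, HC(OMe)3, cat. TsOH, 0 °C to rt; NaHCO3 quench
Reagents that add atoms: methanol, CO
Why: Acid-catalysed addition of methanol to the enol ether (through the oxocarbenium ion) gives the dimethyl ketal while Fischer esterification runs in the same pot with the orthoformate taking up the water; the isolated trisubstituted alkene should not be protonated by the dilute acid and so stays out of conjugation.

Step 3
Reactants: 3 rac-methyl 5,5-dimethoxy-3-methylcyclohex-2-ene-1-carboxylate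
Product: 4 rac-(5,5-dimethoxy-3-methylcyclohex-2-en-1-yl)methanol
Conditions: LiAlH4, THF, 0 °C; H2O/aq. NaOH work-up; chromatography on Et3N-treated silica
Reagents that add atoms: none
Why: Hydride reduction of the ester with LiAlH4 gives the primary alcohol, and the ketal and alkene are inert to hydride and to the basic work-up.

Step 4
Reactants: 4 rac-(5,5-dimethoxy-3-methylcyclohex-2-en-1-yl)methanol
Product: 5 [(1S,2R,6R)-4,4-dimethoxy-6-methyl-7-oxabicyclo[4.1.0]heptan-2-yl]methanol (CH2OH cis to the epoxide oxygen)
Conditions: VO(OiPr)3 (2 mol %), trans-N,N'-dihydroxy-N,N'-bis(diphenylacetyl)cyclohexane-1,2-diamine (4 mol %, of the handedness that delivers 5), t-BuOOH (0.5 equiv, anhydrous), toluene, 0 °C; chromatography on Et3N-treated silica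
Reagents that add atoms: tert-butyl hydroperoxide, CC(C)(C)OO
Why: Proposed new method: the primary hydroxyl of 4 binds pentavalent vanadium as an alkoxide beside the η2-bound tert-butyl peroxide, and oxygen passes within this complex to the C3=C4 alkene, so each enantiomer can only be epoxidised on the ring face that carries its own CH2O–V arm. The closest known reaction type is the vanadium–bishydroxamic acid catalysed asymmetric epoxidation of achiral homoallylic alcohols and the kinetic resolution of secondary ones; resolving a primary alcohol whose stereocentre is the allylic ring carbon is the untested part. The oxirane, the only ring closed and a temporary one, forms by concerted intramolecular oxygen-atom transfer across C3=C4 (syn [2+1] addition). The new C4 and C3 centres are fixed relative to C5 by this syn delivery, and the absolute sense comes from the ligand, whose preferred alkene face coincides with the directed face only in (S)-4, so with half an equivalent of peroxide the (R)-enantiomer of 4 should stay behind and be separated by chromatography. The step needs enantiomer discrimination and face selectivity, both secured by the rigid cyclohexene in which the stereocentre sits on the allylic carbon between the alkoxide arm and the alkene; chemoselectivity is no issue because 4 has one electron-rich trisubstituted alkene.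

Step 5
Reactants: 5 [(1S,2R,6R)-4,4-dimethoxy-6-methyl-7-oxabicyclo[4.1.0]heptan-2-yl]methanol
Product: 6 [(1S,2R,6R)-4,4-dimethoxy-6-methyl-7-oxabicyclo[4.1.0]heptan-2-yl]methyl 4-methylbenzenesulfonate
Conditions: TsCl, Et3N, cat. DMAP, CH2Cl2, 0 °C
Reagents that add atoms: 4-methylbenzenesulfonyl chloride, Cc1ccc(cc1)S(Cl)(=O)=O
Why: Sulfonylation (tosylation) of the primary alcohol under amine base leaves epoxide, ketal and all stereocentres untouched; because the CH2O arm is cis to the epoxide oxygen it cannot open the oxirane from the back.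

Step 6
Reactants: 6 [(1S,2R,6R)-4,4-dimethoxy-6-methyl-7-oxabicyclo[4.1.0]heptan-2-yl]methyl 4-methylbenzenesulfonate
Product: 7 (1R,5S,6S)-5-(iodomethyl)-3,3-dimethoxy-1-methyl-7-oxabicyclo[4.1.0]heptane (CH2I cis to the epoxide oxygen)
Conditions: NaI, NaHCO3, acetone, 50 °C
Reagents that add atoms: sodium iodide, [Na+].[I-]
Why: Finkelstein reaction, an SN2 displacement of the primary tosylate by iodide under buffered neutral conditions in which the trisubstituted epoxide and the ketal should persist.

**Side-chain fragment**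

Step 7
Reactants: 8 (2E,6E)-farnesol
Product: 9 (2E,6E)-1-bromo-3,7,11-trimethyldodeca-2,6,10-triene (farnesyl bromide)
Conditions: PBr3, cat. pyridine, Et2O, −10 °C
Reagents that add atoms: phosphorus tribromide, BrP(Br)Br
Why: Bromination of the primary allylic alcohol with PBr3 at low temperature proceeds by SN2 at the primary carbon and keeps the E geometry of the 2,3-alkene.

Step 8
Reactants: 9 (2E,6E)-1-bromo-3,7,11-trimethyldodeca-2,6,10-triene; 10 1-(trimethylsilyl)propyne
Product: 12 trimethyl[(5E,9E)-6,10,14-trimethylpentadeca-5,9,13-trien-1-yn-1-yl]silane, via lithiated silylpropyne 11 (not isolated)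
Conditions: 10, n-BuLi, THF, −78 to −20 °C; then 9, −78 °C to rt
Reagents that add atoms: none
Why: Propargylic lithiation followed by SN2 alkylation with the primary allylic bromide; the silyl group suppresses the allenyl mode and the unhindered bromide reacts without allylic transposition.

Step 9
Reactants: 12 trimethyl[(5E,9E)-6,10,14-trimethylpentadeca-5,9,13-trien-1-yn-1-yl]silane
Product: 13 (5E,9E)-6,10,14-trimethylpentadeca-5,9,13-trien-1-yne
Conditions: K2CO3, MeOH, rt
Reagents that add atoms: none
Why: Protodesilylation of the alkynylsilane by methanolic carbonate, which does not touch the alkenes.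

Step 10
Reactants: 13 (5E,9E)-6,10,14-trimethylpentadeca-5,9,13-trien-1-yne
Product: 15 (1E,5E,9E)-1-iodo-2,6,10,14-tetramethylpentadeca-1,5,9,13-tetraene, via alkenylalane 14 (not isolated)
Conditions: AlMe3 (2 equiv), Cp2ZrCl2 (0.25 equiv), CH2Cl2, 0 °C to rt; then I2, THF, −30 to 0 °C
Reagents that add atoms: trimethylaluminium, C[Al](C)C; iodine, II
Why: Negishi zirconium-catalysed carboalumination adds Me–Al syn across the terminal alkyne with methyl on the internal carbon, and iodinolysis of the C–Al bond with retention fixes the E trisubstituted alkene that becomes C2'=C3'.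

**Coupling and end game**

Step 11
Reactants: 7 (1R,5S,6S)-5-(iodomethyl)-3,3-dimethoxy-1-methyl-7-oxabicyclo[4.1.0]heptane; 15 (1E,5E,9E)-1-iodo-2,6,10,14-tetramethylpentadeca-1,5,9,13-tetraene
Product: 17 (1R,5S,6S)-3,3-dimethoxy-1-methyl-5-[(2E,6E,10E)-3,7,11,15-tetramethylhexadeca-2,6,10,14-tetraen-1-yl]-7-oxabicyclo[4.1.0]heptane, via alkylzinc iodide 16 (not isolated)
Conditions: 7, Zn dust (activated with BrCH2CH2Br/TMSCl), THF/DMA, 40 °C; then 15, PdCl2(dppf) (5 mol %), rt
Reagents that add atoms: none
Why: Negishi coupling, in which zinc insertion into the primary iodide gives an alkylzinc iodide that transmetalates to the alkenylpalladium iodide formed from 15 and zerovalent palladium, and reductive elimination forms C1'–C2' with retention of the E geometry; the cis arrangement of CH2Zn and epoxide oxygen excludes backside 1,3-displacement and the amide cosolvent damps the Lewis acidity of the zinc salts.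

Step 12
Reactants: 17 (1R,5S,6S)-3,3-dimethoxy-1-methyl-5-[(2E,6E,10E)-3,7,11,15-tetramethylhexadeca-2,6,10,14-tetraen-1-yl]-7-oxabicyclo[4.1.0]heptane
Product: 19 (4S,5S)-4-hydroxy-3-methyl-5-[(2E,6E,10E)-3,7,11,15-tetramethylhexadeca-2,6,10,14-tetraen-1-yl]cyclohex-2-en-1-one, via epoxy ketone 18 (not isolated)
Conditions: PPTS (cat.), acetone/H2O 9:1, rt; then Et3N, rt
Reagents that add atoms: water, O
Why: Mild acid-catalysed ketal hydrolysis frees the C1 ketone, and amine-promoted E1cB opening of the β,γ-epoxy ketone (deprotonation at C2, cleavage of C3–O) gives the γ-hydroxy enone with the C4–O bond and C5 untouched, so the cis (4S,5S) configuration is carried over.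

**Compound list**

1 | 3-methoxy-5-methylbenzoic acid | COc1cc(C)cc(c1)C(=O)O | starting material
2 | rac-3-methoxy-5-methylcyclohexa-2,5-diene-1-carboxylic acid | COC1=CC(C(=O)O)C=C(C)C1 | intermediate
3 | rac-methyl 5,5-dimethoxy-3-methylcyclohex-2-ene-1-carboxylate | COC(=O)C1CC(OC)(OC)CC(C)=C1 | intermediate
4 | rac-(5,5-dimethoxy-3-methylcyclohex-2-en-1-yl)methanol | OCC1CC(OC)(OC)CC(C)=C1 | intermediate
5 | [(1S,2R,6R)-4,4-dimethoxy-6-methyl-7-oxabicyclo[4.1.0]heptan-2-yl]methanol | OC[C@H]1CC(OC)(OC)C[C@@]2(C)O[C@@H]12 | intermediate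
6 | [(1S,2R,6R)-4,4-dimethoxy-6-methyl-7-oxabicyclo[4.1.0]heptan-2-yl]methyl 4-methylbenzenesulfonate | Cc1ccc(cc1)S(=O)(=O)OC[C@H]1CC(OC)(OC)C[C@@]2(C)O[C@@H]12 | intermediate
7 | (1R,5S,6S)-5-(iodomethyl)-3,3-dimethoxy-1-methyl-7-oxabicyclo[4.1.0]heptane | IC[C@H]1CC(OC)(OC)C[C@@]2(C)O[C@@H]12 | intermediate
8 | (2E,6E)-farnesol | CC(C)=CCC/C(C)=C/CC/C(C)=C/CO | starting material
9 | (2E,6E)-1-bromo-3,7,11-trimethyldodeca-2,6,10-triene | CC(C)=CCC/C(C)=C/CC/C(C)=C/CBr | intermediate
10 | 1-(trimethylsilyl)propyne | CC#C[Si](C)(C)C | starting material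
11 | [3-(trimethylsilyl)prop-2-yn-1-yl]lithium | [Li]CC#C[Si](C)(C)C | intermediate
12 | trimethyl[(5E,9E)-6,10,14-trimethylpentadeca-5,9,13-trien-1-yn-1-yl]silane | CC(C)=CCC/C(C)=C/CC/C(C)=C/CCC#C[Si](C)(C)C | intermediate
13 | (5E,9E)-6,10,14-trimethylpentadeca-5,9,13-trien-1-yne | CC(C)=CCC/C(C)=C/CC/C(C)=C/CCC#C | intermediate
14 | dimethyl[(1E,5E,9E)-2,6,10,14-tetramethylpentadeca-1,5,9,13-tetraen-1-yl]alumane | CC(C)=CCC/C(C)=C/CC/C(C)=C/CC/C(C)=C/[Al](C)C | intermediate
15 | (1E,5E,9E)-1-iodo-2,6,10,14-tetramethylpentadeca-1,5,9,13-tetraene | CC(C)=CCC/C(C)=C/CC/C(C)=C/CC/C(C)=C/I | intermediate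
16 | {[(1S,2S,6R)-4,4-dimethoxy-6-methyl-7-oxabicyclo[4.1.0]heptan-2-yl]methyl}(iodo)zinc | I[Zn]C[C@H]1CC(OC)(OC)C[C@@]2(C)O[C@@H]12 | intermediate
17 | (1R,5S,6S)-3,3-dimethoxy-1-methyl-5-[(2E,6E,10E)-3,7,11,15-tetramethylhexadeca-2,6,10,14-tetraen-1-yl]-7-oxabicyclo[4.1.0]heptane | CC(C)=CCC/C(C)=C/CC/C(C)=C/CC/C(C)=C/C[C@H]1CC(OC)(OC)C[C@@]2(C)O[C@@H]12 | intermediate
18 | (1R,5S,6S)-1-methyl-5-[(2E,6E,10E)-3,7,11,15-tetramethylhexadeca-2,6,10,14-tetraen-1-yl]-7-oxabicyclo[4.1.0]heptan-3-one | CC(C)=CCC/C(C)=C/CC/C(C)=C/CC/C(C)=C/C[C@H]1CC(=O)C[C@@]2(C)O[C@@H]12 | intermediate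
19 | (4S,5S)-4-hydroxy-3-methyl-5-[(2E,6E,10E)-3,7,11,15-tetramethylhexadeca-2,6,10,14-tetraen-1-yl]cyclohex-2-en-1-one | CC(C)=CCC/C(C)=C/CC/C(C)=C/CC/C(C)=C/C[C@H]1CC(=O)C=C(C)[C@H]1O | target

**Step count**

Total steps: 12. Longest linear sequence: 8 steps (steps 1–6, 11 and 12, from 1 to 19); the side-chain branch is steps 7–10.

**Steps most likely to fail**

First, step 4. The catalyst may discriminate poorly between the two enantiomers of a primary alcohol, or a slow directed oxidation may let unselective background epoxidation erode the enantiomeric purity. The fallback separates the enantiomers by known chemistry and uses the hydroxyl only for face control. It sets out from acid 2, which is crystallised with 1-phenylethylamine (one enantiomer, whichever gives the less soluble salt of the wanted acid) to give 1-phenylethylammonium (R)-3-methoxy-5-methylcyclohexa-2,5-diene-1-carboxylate F1. Cold aqueous NaH2PO4 should liberate (R)-3-methoxy-5-methylcyclohexa-2,5-diene-1-carboxylic acid F2. The conditions of steps 2 and 3 should then give methyl (S)-5,5-dimethoxy-3-methylcyclohex-2-ene-1-carboxylate F3 and (S)-(5,5-dimethoxy-3-methylcyclohex-2-en-1-yl)methanol F4. Achiral hydroxyl-directed epoxidation of F4 (VO(acac)2 cat., t-BuOOH, toluene, rt) should deliver the oxygen syn to the CH2OH group, and the route is rejoined at 5.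

Second, step 11. Zinc insertion into the β-branched iodide may stall, zinc iodide may promote opening of the epoxide by iodide, or the alkylpalladium may undergo β-hydride elimination. The fallback is a B-alkyl Suzuki–Miyaura coupling that avoids zinc salts. It sets out from iodide 7: t-BuLi (2 equiv) is added at −78 °C to 7 and 9-methoxy-9-borabicyclo[3.3.1]nonane in Et2O/THF, and iodine–lithium exchange with immediate capture by boron should give lithium {[(1S,2S,6R)-4,4-dimethoxy-6-methyl-7-oxabicyclo[4.1.0]heptan-2-yl]methyl}(methoxy)-9-borabicyclo[3.3.1]nonan-9-uide F5. This borate is coupled with 15 (PdCl2(dppf), aqueous K3PO4, DMF, rt), and the route is rejoined at 17.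

Third, step 12. With the tetraene chain in place, acid may hydrate or cyclise the chain while the ketal hydrolyses, and pushing the conditions risks dehydration of the γ-hydroxy enone towards a phenol. The fallback reorders the end game so that the unmasking is done on the small ring fragment. It sets out from iodide 7: PPTS in aqueous acetone, then catalytic DBU, should give (4S,5S)-4-hydroxy-5-(iodomethyl)-3-methylcyclohex-2-en-1-one F6. Silylation (TBSCl, imidazole, DMF) gives (4S,5S)-4-[(tert-butyldimethylsilyl)oxy]-5-(iodomethyl)-3-methylcyclohex-2-en-1-one F7. Zinc insertion as in step 11 gives {[(1S,2S)-2-[(tert-butyldimethylsilyl)oxy]-3-methyl-5-oxocyclohex-3-en-1-yl]methyl}(iodo)zinc F8, which is coupled with 15 (PdCl2(dppf), THF/DMA, rt) to (4S,5S)-4-[(tert-butyldimethylsilyl)oxy]-3-methyl-5-[(2E,6E,10E)-3,7,11,15-tetramethylhexadeca-2,6,10,14-tetraen-1-yl]cyclohex-2-en-1-one F9. Desilylation (TBAF buffered with AcOH, THF, 0 °C) rejoins the route at 19.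

**Further compounds**

F1 | step 4 | 1-phenylethylammonium (R)-3-methoxy-5-methylcyclohexa-2,5-diene-1-carboxylate (the structure does not show the hand of the amine) | CC([NH3+])c1ccccc1.[O-]C(=O)[C@H]1C=C(OC)CC(C)=C1
F2 | step 4 | (R)-3-methoxy-5-methylcyclohexa-2,5-diene-1-carboxylic acid | OC(=O)[C@H]1C=C(OC)CC(C)=C1
F3 | step 4 | methyl (S)-5,5-dimethoxy-3-methylcyclohex-2-ene-1-carboxylate | COC(=O)[C@H]1CC(OC)(OC)CC(C)=C1
F4 | step 4 | (S)-(5,5-dimethoxy-3-methylcyclohex-2-en-1-yl)methanol | OC[C@H]1CC(OC)(OC)CC(C)=C1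
F5 | step 11 | lithium {[(1S,2S,6R)-4,4-dimethoxy-6-methyl-7-oxabicyclo[4.1.0]heptan-2-yl]methyl}(methoxy)-9-borabicyclo[3.3.1]nonan-9-uide | [Li+].CO[B-]1(C[C@H]2CC(OC)(OC)C[C@@]3(C)O[C@@H]23)C2CCCC1CCC2
F6 | step 12 | (4S,5S)-4-hydroxy-5-(iodomethyl)-3-methylcyclohex-2-en-1-one | IC[C@H]1CC(=O)C=C(C)[C@H]1O
F7 | step 12 | (4S,5S)-4-[(tert-butyldimethylsilyl)oxy]-5-(iodomethyl)-3-methylcyclohex-2-en-1-one | IC[C@H]1CC(=O)C=C(C)[C@H]1O[Si](C)(C)C(C)(C)C
F8 | step 12 | {[(1S,2S)-2-[(tert-butyldimethylsilyl)oxy]-3-methyl-5-oxocyclohex-3-en-1-yl]methyl}(iodo)zinc | I[Zn]C[C@H]1CC(=O)C=C(C)[C@H]1O[Si](C)(C)C(C)(C)C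
F9 | step 12 | (4S,5S)-4-[(tert-butyldimethylsilyl)oxy]-3-methyl-5-[(2E,6E,10E)-3,7,11,15-tetramethylhexadeca-2,6,10,14-tetraen-1-yl]cyclohex-2-en-1-one | CC(C)=CCC/C(C)=C/CC/C(C)=C/CC/C(C)=C/C[C@H]1CC(=O)C=C(C)[C@H]1O[Si](C)(C)C(C)(C)C
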